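In the cyclohexene ring (C1 the carbinol carbon, C3=C4 the double bond) the hydroxyl on C1 and the alkynyl carbon on C4 stand para and flank the C5(CH3)2–C6H2 edge. A temporary O–C(=O) bridge from the C1 oxygen to C4 makes the ring the cycloadduct of a 2-pyrone, so one catalytic enantioselective inverse-electron-demand Diels–Alder reaction of ethyl 4-methyl-2-oxo-2H-pyran-3-carboxylate with isobutylene forms C6–C1 and C5–C4 and sets the carbinol centre. The bridge is then opened and its carbonyl lost as CO2, the activating ester becoming the first alkyne carbon. Hydroalkynylation, Horner–Wadsworth–Emmons olefination and a Stille coupling attach the all-E polyene.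

Key step: step 2

Remark (assumption): the (S,S) ligand is assigned to the wanted enantiomer by the square-planar chelate model of the copper bis(oxazoline) complex; if a pilot run shows the opposite sense of induction, the (R,R) ligand is used with no other change.

Step 1
Reactants: 1 diethyl 2-(propan-2-ylidene)malonate
Product: 3 ethyl 4-methyl-2-oxo-2H-pyran-3-carboxylate, via dienamine diester 2 (not isolated)
Conditions: Me2NCH(OMe)2 (1.2 equiv), neat, 110 °C; evaporate; then AcOH/H2O (4:1), 90 °C
Reagents that add atoms: N,N-dimethylformamide dimethyl acetal COC(OC)N(C)C; water O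
Why: The vinylogously acidic methyl group of the alkylidene malonate condenses with the amide acetal to the enamine, and aqueous acid then hydrolyses the enamine to the enol, which lactonises onto the cis ester with loss of ethanol (condensation then enol lactonisation, a standard route to 2-pyrone-3-carboxylates).

Step 2
Reactants: 3 ethyl 4-methyl-2-oxo-2H-pyran-3-carboxylate; 4 2-methylpropene (isobutylene)
Product: 5 ethyl (1S,4R)-5,8,8-trimethyl-3-oxo-2-oxabicyclo[2.2.2]oct-5-ene-4-carboxylate
Conditions: Cu(OTf)2 (10 mol %), 2,2'-(propane-2,2-diyl)bis[(4S)-4-tert-butyl-4,5-dihydrooxazole] (11 mol %), 4 Å molecular sieves, isobutylene (5 equiv, condensed), CH2Cl2, −20 °C to rt, sealed vessel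
Reagents that add atoms: none
Why: The pyrone chelates the divalent copper centre through its lactone and ester carbonyls, which lowers the diene LUMO so that the nucleophilic alkene adds in a concerted but strongly asynchronous [4+2] cycloaddition, the CH2 terminus of isobutylene bonding to the electrophilic pyrone C6 and the cation-stabilising C(CH3)2 carbon bonding to C3. The closest known reaction type is the chiral-Lewis-acid-catalysed inverse-electron-demand Diels–Alder reaction of 3-carboalkoxy-2-pyrones with electron-rich alkenes, which gives bridged bicyclic lactones. The six-membered carbocycle is closed by intermolecular [4+2] cycloaddition, suprafacial on both partners, and the O–C(=O) unit of the pyrone is carried into the product as the lactone bridge of the 2-oxabicyclo[2.2.2]octene. The two bridgehead stereocentres form together and depend on each other, so their absolute configuration is decided only by which face of the chelated pyrone the tert-butyl groups of the C2-symmetric ligand leave open, and because each carbon of isobutylene carries two identical substituents there is no endo/exo question. The step needs regioselectivity, which the polarity match secures, enantioface selectivity, which two-point binding to the chiral complex secures, and survival of the bridge, which the low temperature secures against retro-[4+2] loss of CO2.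

Step 3
Reactants: 5 ethyl (1S,4R)-5,8,8-trimethyl-3-oxo-2-oxabicyclo[2.2.2]oct-5-ene-4-carboxylate
Product: 7 ethyl (4S)-4-hydroxy-2,6,6-trimethylcyclohex-2-ene-1-carboxylate (both C1 epimers), via cis-hydroxy malonic half-acid 6 (not isolated)
Conditions: LiOH·H2O (1.2 equiv), THF/H2O, 0 °C; 1 M HCl to pH 3, extract; then toluene, 100 °C
Reagents that add atoms: none
Why: Hydroxide should open the strained bridged lactone faster than it attacks the hindered ethyl ester, and the malonic half-acid so released loses CO2 on warming through the cyclic hydrogen-transfer transition state (malonic-type decarboxylation), the ester dienol ketonising at the α-carbon while the carbinol centre is untouched.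

Step 4
Reactants: 7 ethyl (4S)-4-hydroxy-2,6,6-trimethylcyclohex-2-ene-1-carboxylate
Product: 9 (4R)-4-hydroxy-2,6,6-trimethylcyclohex-1-ene-1-carbaldehyde, via deconjugated hydroxy aldehyde 8 (not isolated)
Conditions: i-Bu2AlH (2.3 equiv), CH2Cl2, −78 °C; MeOH, then aq. potassium sodium tartrate; crude product, DBU (0.2 equiv), CH2Cl2, 0 °C to rt
Reagents that add atoms: none
Why: Partial reduction of the hindered ester should stop at the aluminium hemiacetal at −78 °C (DIBAL-H ester-to-aldehyde reduction), and the amidine base then moves the β,γ double bond into conjugation through the dienolate, which erases the epimeric centre and leaves the carbinol centre unchanged (its descriptor changes to R only because the priorities change).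

Step 5
Reactants: 9 (4R)-4-hydroxy-2,6,6-trimethylcyclohex-1-ene-1-carbaldehyde
Product: 10 (1R)-4-ethynyl-3,5,5-trimethylcyclohex-3-en-1-ol
Conditions: dimethyl (1-diazo-2-oxopropyl)phosphonate (1.5 equiv), K2CO3 (2 equiv), MeOH, 0 °C to rt
Reagents that add atoms: dimethyl (1-diazo-2-oxopropyl)phosphonate CC(=O)C(=[N+]=[N-])P(=O)(OC)OC
Why: Seyferth–Gilbert homologation with the Ohira–Bestmann reagent should convert the enal into the terminal enyne through the diazoalkene and 1,2-hydride shift of the alkylidene carbene, under carbonate conditions mild enough to spare the hydroxy enal.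

Step 6
Reactants: 10 (1R)-4-ethynyl-3,5,5-trimethylcyclohex-3-en-1-ol; 11 ethyl but-2-ynoate
Product: 12 ethyl (2E)-5-[(4R)-4-hydroxy-2,6,6-trimethylcyclohex-1-en-1-yl]-3-methylpent-2-en-4-ynoate
Conditions: Pd(OAc)2 (3 mol %), tris(2,6-dimethoxyphenyl)phosphine (3 mol %), toluene, rt
Reagents that add atoms: none
Why: Palladium-catalysed addition of the terminal (donor) alkyne C–H bond across the alkynoate (acceptor) proceeds by syn carbopalladation with the alkynyl group delivered to the β-carbon and protonolysis with retention, so the alkynyl group and the ester end up trans (hydroalkynylation of an ynoate, 2E by mechanism).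

Step 7
Reactants: 12 ethyl (2E)-5-[(4R)-4-hydroxy-2,6,6-trimethylcyclohex-1-en-1-yl]-3-methylpent-2-en-4-ynoate
Product: 13 (1R)-4-[(3E)-5-hydroxy-3-methylpent-3-en-1-yn-1-yl]-3,5,5-trimethylcyclohex-3-en-1-ol
Conditions: i-Bu2AlH (3.3 equiv), CH2Cl2, −78 °C to −40 °C; aq. potassium sodium tartrate
Reagents that add atoms: none
Why: DIBAL-H 1,2-reduction of the conjugated ester gives the allylic alcohol without touching the alkyne or the alkene geometry.

Step 8
Reactants: 13 (1R)-4-[(3E)-5-hydroxy-3-methylpent-3-en-1-yn-1-yl]-3,5,5-trimethylcyclohex-3-en-1-ol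
Product: 14 (2E)-5-[(4R)-4-hydroxy-2,6,6-trimethylcyclohex-1-en-1-yl]-3-methylpent-2-en-4-ynal
Conditions: activated MnO2 (15 equiv), CH2Cl2, rt, dark
Reagents that add atoms: none
Why: MnO2 allylic oxidation takes only the primary allylic alcohol and leaves the homoallylic ring carbinol alone.

Step 9
Reactants: 15 prop-2-yn-1-ol
Product: 17 (2E)-3-iodo-2-methylprop-2-en-1-ol, via alkenylalane 16 (not isolated)
Conditions: Me3Al (3 equiv), Cp2ZrCl2 (0.25 equiv), CH2Cl2, 0 °C to rt; then I2, THF, −30 °C to 0 °C; aq. K2CO3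
Reagents that add atoms: trimethylaluminium C[Al](C)C; iodine II
Why: Zirconocene-catalysed syn methylalumination of the terminal alkyne puts methyl on the internal and aluminium on the terminal carbon, and iodinolysis with retention gives the E iodoalkene (carboalumination then iododealumination).

Step 10
Reactants: 17 (2E)-3-iodo-2-methylprop-2-en-1-ol
Product: 18 (1E)-3-bromo-1-iodo-2-methylprop-1-ene
Conditions: CBr4 (1.2 equiv), PPh3 (1.2 equiv), CH2Cl2, 0 °C
Reagents that add atoms: tetrabromomethane BrC(Br)(Br)Br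
Why: Appel bromination substitutes the primary allylic hydroxyl by SN2 displacement and leaves the iodoalkene geometry untouched.

Step 11
Reactants: 18 (1E)-3-bromo-1-iodo-2-methylprop-1-ene
Product: 19 diethyl [(2E)-3-iodo-2-methylprop-2-en-1-yl]phosphonate
Conditions: P(OEt)3 (1.5 equiv), neat, 100 °C
Reagents that add atoms: triethyl phosphite CCOP(OCC)OCC
Why: Michaelis–Arbuzov reaction of the primary allylic bromide gives the allylic phosphonate with the alkene geometry retained.

Step 12
Reactants: 14 (2E)-5-[(4R)-4-hydroxy-2,6,6-trimethylcyclohex-1-en-1-yl]-3-methylpent-2-en-4-ynal; 19 diethyl [(2E)-3-iodo-2-methylprop-2-en-1-yl]phosphonate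
Product: 20 (1R)-4-[(3E,5E,7E)-8-iodo-3,7-dimethylocta-3,5,7-trien-1-yn-1-yl]-3,5,5-trimethylcyclohex-3-en-1-ol
Conditions: 19 (2.2 equiv), LiN(SiMe3)2 (2.1 equiv), THF, −78 °C; then 14, −78 °C to 0 °C
Reagents that add atoms: none
Why: Horner–Wadsworth–Emmons olefination of the enal with the lithiated allylic phosphonate should give the new disubstituted double bond E through the equilibrating anti adduct, the excess anion covering the free hydroxyl and the low temperature preserving the iodoalkene geometry.

Step 13
Reactants: 21 pent-4-yn-1-ol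
Product: 23 (4E)-5-iodo-4-methylpent-4-en-1-ol, via alkenylalane 22 (not isolated)
Conditions: Me3Al (3 equiv), Cp2ZrCl2 (0.25 equiv), CH2Cl2, 0 °C to rt; then I2, THF, −30 °C to 0 °C; aq. K2CO3
Reagents that add atoms: trimethylaluminium C[Al](C)C; iodine II
Why: The same zirconocene-catalysed syn methylalumination and iodinolysis with retention set the E trisubstituted iodoalkene of the tail.

Step 14
Reactants: 23 (4E)-5-iodo-4-methylpent-4-en-1-ol; 24 (E)-1,2-bis(tributylstannyl)ethene
Product: 25 (4E,6E)-4-methyl-7-(tributylstannyl)hepta-4,6-dien-1-ol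
Conditions: 24 (2.5 equiv), PdCl2(MeCN)2 (5 mol %), DMF, rt
Reagents that add atoms: none
Why: Stille coupling proceeds with retention at both sp2 carbons, and the excess of the bis-stannane suppresses the second coupling so that the dienylstannane is obtained.

Step 15
Reactants: 20 (1R)-4-[(3E,5E,7E)-8-iodo-3,7-dimethylocta-3,5,7-trien-1-yn-1-yl]-3,5,5-trimethylcyclohex-3-en-1-ol; 25 (4E,6E)-4-methyl-7-(tributylstannyl)hepta-4,6-dien-1-ol
Product: 26 (1R)-4-[(3E,5E,7E,9E,11E)-15-hydroxy-3,7,12-trimethylpentadeca-3,5,7,9,11-pentaen-1-yn-1-yl]-3,5,5-trimethylcyclohex-3-en-1-ol (CNP0344116.1)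
Conditions: Pd2(dba)3 (5 mol %), AsPh3 (20 mol %), DMF, rt, argon, dark
Reagents that add atoms: none
Why: Stille coupling with zerovalent palladium joins the two stereodefined alkenyl partners with retention under neutral conditions that should tolerate both free hydroxyls and the pentaenyne.

Compound list
1 | diethyl 2-(propan-2-ylidene)malonate | CCOC(=O)C(=C(C)C)C(=O)OCC | starting material
2 | diethyl 2-[(3E)-4-(dimethylamino)but-3-en-2-ylidene]malonate | CCOC(=O)C(C(=O)OCC)=C(C)/C=C/N(C)C | intermediate (not isolated)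
3 | ethyl 4-methyl-2-oxo-2H-pyran-3-carboxylate | CCOC(=O)C1=C(C)C=COC1=O | intermediate
4 | 2-methylpropene (isobutylene) | CC(C)=C | starting material
5 | ethyl (1S,4R)-5,8,8-trimethyl-3-oxo-2-oxabicyclo[2.2.2]oct-5-ene-4-carboxylate | O=C1O[C@H]2CC(C)(C)[C@]1(C(=O)OCC)C(C)=C2 | intermediate
6 | (1S,4S)-1-(ethoxycarbonyl)-4-hydroxy-2,6,6-trimethylcyclohex-2-ene-1-carboxylic acid | OC(=O)[C@@]1(C(=O)OCC)C(C)=C[C@@H](O)CC1(C)C | intermediate (not isolated)
7 | ethyl (4S)-4-hydroxy-2,6,6-trimethylcyclohex-2-ene-1-carboxylate (both C1 epimers) | CCOC(=O)C1C(C)=C[C@@H](O)CC1(C)C | intermediate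
8 | (4S)-4-hydroxy-2,6,6-trimethylcyclohex-2-ene-1-carbaldehyde (both C1 epimers) | O=CC1C(C)=C[C@@H](O)CC1(C)C | intermediate (not isolated)
9 | (4R)-4-hydroxy-2,6,6-trimethylcyclohex-1-ene-1-carbaldehyde | O=CC1=C(C)C[C@@H](O)CC1(C)C | intermediate
10 | (1R)-4-ethynyl-3,5,5-trimethylcyclohex-3-en-1-ol | C#CC1=C(C)C[C@@H](O)CC1(C)C | intermediate
11 | ethyl but-2-ynoate | CC#CC(=O)OCC | starting material
12 | ethyl (2E)-5-[(4R)-4-hydroxy-2,6,6-trimethylcyclohex-1-en-1-yl]-3-methylpent-2-en-4-ynoate | CCOC(=O)/C=C(\C)C#CC1=C(C)C[C@@H](O)CC1(C)C | intermediate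
13 | (1R)-4-[(3E)-5-hydroxy-3-methylpent-3-en-1-yn-1-yl]-3,5,5-trimethylcyclohex-3-en-1-ol | OC/C=C(\C)C#CC1=C(C)C[C@@H](O)CC1(C)C | intermediate
14 | (2E)-5-[(4R)-4-hydroxy-2,6,6-trimethylcyclohex-1-en-1-yl]-3-methylpent-2-en-4-ynal | O=C/C=C(\C)C#CC1=C(C)C[C@@H](O)CC1(C)C | intermediate
15 | prop-2-yn-1-ol | C#CCO | starting material
16 | dimethylalumanyl (2E)-3-(dimethylalumanyl)-2-methylprop-2-en-1-olate | C[Al](C)OC/C(C)=C/[Al](C)C | intermediate (not isolated)
17 | (2E)-3-iodo-2-methylprop-2-en-1-ol | OC/C(C)=C/I | intermediate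
18 | (1E)-3-bromo-1-iodo-2-methylprop-1-ene | BrC/C(C)=C/I | intermediate
19 | diethyl [(2E)-3-iodo-2-methylprop-2-en-1-yl]phosphonate | CCOP(=O)(OCC)C/C(C)=C/I | intermediate
20 | (1R)-4-[(3E,5E,7E)-8-iodo-3,7-dimethylocta-3,5,7-trien-1-yn-1-yl]-3,5,5-trimethylcyclohex-3-en-1-ol | I/C=C(C)/C=C/C=C(\C)C#CC1=C(C)C[C@@H](O)CC1(C)C | intermediate
21 | pent-4-yn-1-ol | C#CCCCO | starting material
22 | dimethylalumanyl (4E)-5-(dimethylalumanyl)-4-methylpent-4-en-1-olate | C[Al](C)OCCC/C(C)=C/[Al](C)C | intermediate (not isolated)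
23 | (4E)-5-iodo-4-methylpent-4-en-1-ol | OCCC/C(C)=C/I | intermediate
24 | (E)-1,2-bis(tributylstannyl)ethene | CCCC[Sn](CCCC)(CCCC)/C=C/[Sn](CCCC)(CCCC)CCCC | starting material
25 | (4E,6E)-4-methyl-7-(tributylstannyl)hepta-4,6-dien-1-ol | OCCC/C(C)=C/C=C/[Sn](CCCC)(CCCC)CCCC | intermediate
26 | (1R)-4-[(3E,5E,7E,9E,11E)-15-hydroxy-3,7,12-trimethylpentadeca-3,5,7,9,11-pentaen-1-yn-1-yl]-3,5,5-trimethylcyclohex-3-en-1-ol | CC1=C(C#C/C(C)=C/C=C/C(C)=C/C=C/C=C(\C)CCCO)C(C)(C)C[C@H](O)C1 | target

Total step count: 15. Longest linear sequence: 10 steps (steps 1 to 8, then 12 and 15).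

Steps most likely to fail

Step 2. The weakly nucleophilic dialkyl alkene may add too slowly or with poor face discrimination, and it may oligomerise under the Lewis acid; the new bond also joins two fully substituted carbons. The fallback sets out from 3 and 4 and returns at 10. The cycloaddition is run without chiral ligand (Yb(OTf)3, CH2Cl2, rt, sealed vessel, or under 10 kbar without catalyst) to give racemic ethyl 5,8,8-trimethyl-3-oxo-2-oxabicyclo[2.2.2]oct-5-ene-4-carboxylate F1. The conditions of steps 3 to 5 then lead through the racemic cis-1-(ethoxycarbonyl)-4-hydroxy-2,6,6-trimethylcyclohex-2-ene-1-carboxylic acid F2 to racemic ethyl 4-hydroxy-2,6,6-trimethylcyclohex-2-ene-1-carboxylate F3, through racemic 4-hydroxy-2,6,6-trimethylcyclohex-2-ene-1-carbaldehyde F4 to racemic 4-hydroxy-2,6,6-trimethylcyclohex-1-ene-1-carbaldehyde F5, and on to racemic 4-ethynyl-3,5,5-trimethylcyclohex-3-en-1-ol F6. Lipase-catalysed kinetic resolution (Burkholderia cepacia lipase, vinyl acetate, t-BuOMe, rt) is expected, by the usual size rule for secondary alcohols with the CH2 next to the quaternary carbon as the large group, to acetylate the R alcohol to (1R)-4-ethynyl-3,5,5-trimethylcyclohex-3-en-1-yl acetate F7 and to leave (1S)-4-ethynyl-3,5,5-trimethylcyclohex-3-en-1-ol F8. F7 is separated and methanolysed (K2CO3, MeOH) to 10.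

Step 4. Reduction may run past the aldehyde stage to the primary alcohol, or the base treatment may cause loss of the ring hydroxyl by elimination. The fallback sets out from 7 and returns at 8. Full reduction with LiAlH4 (THF, 0 °C) gives (1S)-4-(hydroxymethyl)-3,5,5-trimethylcyclohex-2-en-1-ol F9 as both C4 epimers. Chemoselective oxidation of its primary hydroxyl (TEMPO cat., PhI(OAc)2, CH2Cl2, rt) gives 8, which is isomerised to 9 with DBU as in step 4, or on basic alumina if elimination is the problem.

Step 12. Alkene geometry may be lost, either at the new double bond or at the iodoalkene through the delocalised phosphonate anion. The fallback sets out from 14 and returns at 20, and sets the trisubstituted iodoalkene by carbometalation instead of carrying it through an anion. Horner–Wadsworth–Emmons reaction of 14 with commercial diethyl [3-(trimethylsilyl)prop-2-yn-1-yl]phosphonate (LiN(SiMe3)2, THF, −78 °C) gives (1R)-3,5,5-trimethyl-4-[(3E,5E)-3-methyl-8-(trimethylsilyl)octa-3,5-diene-1,7-diyn-1-yl]cyclohex-3-en-1-ol F10. Desilylation (K2CO3, MeOH) gives (1R)-3,5,5-trimethyl-4-[(3E,5E)-3-methylocta-3,5-diene-1,7-diyn-1-yl]cyclohex-3-en-1-ol F11. Zirconocene-catalysed methylalumination of the terminal alkyne (Me3Al, Cp2ZrCl2, CH2Cl2) gives the alkenylalane dimethylalumanyl (1R)-4-[(3E,5E,7E)-8-(dimethylalumanyl)-3,7-dimethylocta-3,5,7-trien-1-yn-1-yl]-3,5,5-trimethylcyclohex-3-en-1-olate F12, which is iodinated in the same flask (I2, THF, −30 °C) to 20.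

Further compounds
F1 | step 2 | racemic ethyl 5,8,8-trimethyl-3-oxo-2-oxabicyclo[2.2.2]oct-5-ene-4-carboxylate | O=C1OC2CC(C)(C)C1(C(=O)OCC)C(C)=C2
F2 | step 2 | racemic cis-1-(ethoxycarbonyl)-4-hydroxy-2,6,6-trimethylcyclohex-2-ene-1-carboxylic acid | OC(=O)C1(C(=O)OCC)C(C)=CC(O)CC1(C)C
F3 | step 2 | racemic ethyl 4-hydroxy-2,6,6-trimethylcyclohex-2-ene-1-carboxylate | CCOC(=O)C1C(C)=CC(O)CC1(C)C
F4 | step 2 | racemic 4-hydroxy-2,6,6-trimethylcyclohex-2-ene-1-carbaldehyde | O=CC1C(C)=CC(O)CC1(C)C
F5 | step 2 | racemic 4-hydroxy-2,6,6-trimethylcyclohex-1-ene-1-carbaldehyde | O=CC1=C(C)CC(O)CC1(C)C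
F6 | step 2 | racemic 4-ethynyl-3,5,5-trimethylcyclohex-3-en-1-ol | C#CC1=C(C)CC(O)CC1(C)C
F7 | step 2 | (1R)-4-ethynyl-3,5,5-trimethylcyclohex-3-en-1-yl acetate | C#CC1=C(C)C[C@@H](OC(C)=O)CC1(C)C
F8 | step 2 | (1S)-4-ethynyl-3,5,5-trimethylcyclohex-3-en-1-ol | C#CC1=C(C)C[C@H](O)CC1(C)C
F9 | step 4 | (1S)-4-(hydroxymethyl)-3,5,5-trimethylcyclohex-2-en-1-ol (both C4 epimers) | OCC1C(C)=C[C@@H](O)CC1(C)C
F10 | step 12 | (1R)-3,5,5-trimethyl-4-[(3E,5E)-3-methyl-8-(trimethylsilyl)octa-3,5-diene-1,7-diyn-1-yl]cyclohex-3-en-1-ol | C[Si](C)(C)C#C/C=C/C=C(\C)C#CC1=C(C)C[C@@H](O)CC1(C)C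
F11 | step 12 | (1R)-3,5,5-trimethyl-4-[(3E,5E)-3-methylocta-3,5-diene-1,7-diyn-1-yl]cyclohex-3-en-1-ol | C#C/C=C/C=C(\C)C#CC1=C(C)C[C@@H](O)CC1(C)C
F12 | step 12 | dimethylalumanyl (1R)-4-[(3E,5E,7E)-8-(dimethylalumanyl)-3,7-dimethylocta-3,5,7-trien-1-yn-1-yl]-3,5,5-trimethylcyclohex-3-en-1-olate | C[Al](C)/C=C(C)/C=C/C=C(\C)C#CC1=C(C)C[C@@H](O[Al](C)C)CC1(C)C
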